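It is impossible for a flask to hold more product than the electrophile charged: in the summer run at 4.00 h, 93 % product and 8 % electrophile add up to the charge within a scatter of 1.5 percentage points. So oak's ceiling is 0.040 M and maple's 0.60 M. I ask how fast each ceiling is approached, and whether the row can turn over.

| setting | summer | dawn | winter | oak | alder | larch | cedar | maple |
|---|---|---|---|---|---|---|---|---|
| electrophile | 0.036 M | 0.16 M | 0.48 M | 0.040 M | 0.080 M | 0.15 M | 0.30 M | 0.60 M |
| nucleophile | 0.90 M | 0.90 M | 0.90 M | 0.900 M | 0.900 M | 0.900 M | 0.900 M | 0.900 M |
| free base | 0.30 M | 0.30 M | 0.30 M | 0.300 M | 0.300 M | 0.300 M | 0.300 M | 0.300 M |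
| remark | run made earlier | run made earlier | run made earlier |  |  |  |  |  |
| time |  |  |  | 5.0 h | 5.0 h | 5.0 h | 5.0 h | 5.0 h |

- summer (time / h: product / %, electrophile / %): 0.250: 15, 82; 0.500: 31, 69; 1.00: 54, 48; 2.00: 75, 25; 4.00: 93, 8
- dawn (time / h: product / %, electrophile / %): 0.667: 35, 63; 1.33: 57, 42; 2.00: 71, 30; 3.00: 82, 19; 4.00: 89, 14
- winter (time / h: product / %, electrophile / %): 0.250: 15, 82; 0.500: 30, 73; 1.00: 41, 56; 2.00: 57, 41; 4.00: 75, 23

(each reading ± 1.5 percentage points)

- the analysis behind the earlier runs scatters by 1.5 percentage points, standard deviation
- "hardly changes" means that all values lie within two and a half points (for a concentration: within two and a half percent of the largest)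

- [product] at the end for oak, alder, larch, cedar, maple, in this order
- how the row runs (rises, then falls / falls all the way / hardly changes / rises all the way / falls, then rises)

The summer run has nucleophile far above electrophile, so it is pseudo-first-order. With 25 % of the electrophile left at 2.00 h, I read a rate constant k of 0.693 /h, a time constant of 1.44 h. Without any braking, 5.0 h leaves 3.13 % of the electrophile.

The winter run does brake. It matches the summer run at 0.250 h, with 82 % left, but between 2.00 h and 4.00 h its local constant is 0.289 /h, lower than k, at a mean product of 0.317 M. I take the local constant as k divided by one plus P/C, with P the product. The winter reading then gives 0.227 M for C, the braking concentration: the product concentration at which the local constant is half of k.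

Can the row turn over? By this rule, at equal product a larger charge has more electrophile left and the same local constant, so its curve stays above. Integrating, the time to convert a fraction x of a charge E is (one plus E/C) times ln(one over one minus x), less Ex/C, all divided by k. By my estimate, maple reaches 0.30 M, half of its charge and cedar's whole ceiling, after 1.74 h, earlier than 5.0 h. So I commit to a row that rises all the way.

The forecast gives 0.038 M, 0.075 M, 0.137 M, 0.257 M and 0.46 M, and says the row rises all the way: “Absolute product still rises throughout”. Its braking value is 0.18 M, not my 0.227 M, and my rule reaches its maple value at 4.73 h, sooner than 5.0 h, so my maple lies slightly above the forecast's.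

The flask gives 0.0384 M, 0.0761 M, 0.140 M, 0.264 M and 0.444 M: the row rises all the way.

    nucleophile + acid set free ⇌ protonated nucleophile, settled at all times (K = 75.6 /M)
    nucleophile ⇌ dormant form (K = 0.836, k = 1.44 × 10⁻⁵ /s)
    electrophile + nucleophile → acid set free + product (k = 2.35 × 10⁻⁴ /M/s)
    acid set free + free base ⇌ salt of the base (K = 1.65 × 10⁵ /M, k = 0.00630 /M/s)

Oak's electrophile has a half-life of 0.91 h by its reaction with the nucleophile as charged, shorter than the 13 h of oak's nucleophile by the forward step to the dormant form. At 2.10 h, oak's forward step to the dormant form uses nucleophile 6.6 times as fast as the product step does. At 5.00 h, maple's product stands at 73.9 % of its charge and cedar's at 88.0 % of its charge. With C, the rule reaches maple's fraction after 4.25 h and cedar's after 5.43 h.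

All runs are simulated on assumed constants.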